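Slowness shows first: in the midnight run, a closed flask, monomer in chains needs 3.00 d to reach 58.2%, and it then stands near 62.9% at 10.0 d.

in all of them: pre-initiator 5 mol%

| charge | free monomer | transfer agent | protic impurity | remark | time |
|---|---|---|---|---|---|
| midnight | 0.30 M | 9 mM | 0.30 M | run made earlier |  |
| dusk | 0.30 M | 6 mM | 0.30 M | run made earlier |  |
| winter | 0.30 M | 14 mM | 0.30 M | run made earlier |  |
| north | 0.30 M (fed, over 8.00 d) | 9.00 mM | 0.300 M | all but free monomer at the start; free monomer goes in evenly over 8.00 d, the run ends at 10 d | 10 d |
| south | 0.30 M | 9.00 mM | 0.300 M | a closed flask charged with all of it at once and left for 10 d | 10 d |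
| south-west | 0.30 M | 9.00 mM | 0.300 M | a tube with plug flow, the mixed feed as stated, residence time 10 d | 10 d |
| south-east | 0.30 M | 9.00 mM | 0.300 M | a single well-mixed tank run continuously and read at steady state, 10 d in it on average |  |

- midnight (time / d: monomer in chains / %): 1.25: 47.2; 3.00: 58.2; 4.00: 60.6; 6.00: 61.7; 8.00: 62.7; 10.0: 62.9
- dusk (time / d: monomer in chains / %): 1.04: 39.7; 1.67: 57.0; 2.00: 59.2; 3.00: 63.0; 5.00: 62.5; 8.00: 61.9; 12.0: 64.2
- winter (time / d: monomer in chains / %): 0.625: 18.3; 1.67: 51.2; 3.00: 55.7; 5.00: 60.0; 8.00: 58.6; 10.0: 61.7; 12.0: 58.5

(readings scatter by 1 percentage point)

- the set-up with the highest amount of monomer in chains at the outlet or at the end, in percent of the free monomer put in ("none" if the first two lie within 2 percentage points) (north / south / south-west / south-east / none)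
- amount of monomer in chains at the outlet or at the end, in percent of the free monomer put in, north
- amount of monomer in chains at the outlet or at the end, in percent of the free monomer put in, south
- amount of monomer in chains at the outlet or at the end, in percent of the free monomer put in, south-west
- amount of monomer in chains at the outlet or at the end, in percent of the free monomer put in, south-east

- the stated concentrations are those of everything mixed, before any reaction; amounts are the same in each set-up
- the numbers in the tables scatter by 1 percentage point (one standard deviation)
- reactions considered so far: protic impurity + free monomer -> quenched substrate; free monomer + living end -> monomer in chains + living end; living end + transfer agent -> dead chain; pre-initiator -> initiator; free monomer + initiator -> living end + monomer in chains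
- the feed brings no volume worth counting
- the earlier runs were made in a closed, stirred flask

Free monomer has two exits, into chains and into quenched substrate. Quench needs no living end, so I read what the midnight plateau lacks as quenched. The number to carry is 1.70, the split or selectivity factor: monomer in chains per monomer quenched. It is a reading and carries the scatter. Both exits are first order in free monomer, so [free monomer] cancels from their ratio at any moment, and the momentary split follows [living end] and [initiator] over [protic impurity].

The first chemist says the split belongs to the recipe. The last readings stand at 64.2% in the dusk run with 6 mM of transfer agent and 58.5% in the winter run with 14 mM, the amounts are the same in each set-up, and this chemist expects transfer agent to have killed the ends before late monomer enters north. So north should give the midnight plateau again.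

The second chemist says the split is a time average. The closed midnight flask stands at 58.2% by 3.00 d, a stretch that starts with no living end in the charge, while north's feed lasts 8.00 d, which is longer. The pre-initiator charge of 15.0 mM is also larger than the 9.00 mM of transfer agent, so up to 6.00 mM of ends can outlast it.

I side with the second for north and expect it to clear the plateau by more than 2 percentage points. A plug in the tube lives the closed flask's history, so for south and south-west I take the first chemist's split.

The forecast agrees in direction, with north best, 72% for north, 62% for south, 62% for south-west and 67% for south-east, because “Feeding keeps monomer scarce while living ends build”.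

The simulation gives north 69.7%, south 61.4%, south-west 61.4% and south-east 66.2%, so north is best. The first chemist's view holds in south and south-west, whose split is 1.59.

    protic impurity + free monomer → quenched substrate (k = 2.27 × 10⁻⁵ /M/s)
    free monomer + living end → monomer in chains + living end, rate k2*[living end]*[free monomer] (k = 0.00379 /M/s)
    living end + transfer agent → dead chain (kL = 9.70 × 10⁻⁴ /M/s)
    pre-initiator → initiator (k = 1.04 × 10⁻⁵ /s)
    free monomer + initiator → living end + monomer in chains (k = 1.40 × 10⁻⁴ /M/s)

North's whole-run split is 2.30, higher than the midnight 1.70, and at 10.0 d growth uses free monomer 3.4 times as fast as quench, with [living end] at 0.00427 M against 8.06 × 10⁻⁴ M in south. The neighbour flask, north with 0.75 M of free monomer and its loadings held, so that protic impurity stands at 0.400 equiv, reaches a split of 7.47, with 88.2% of monomer in chains.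

The readings stem from a simulated flask on assumed constants, noise included.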